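## Structural features

The target is a daucane-type diester on a cis-fused hydroazulene: a cyclopentane (C8a, C1, C2, C3, C3a) shares the bond C3a–C8a with a cycloheptene (C3a, C4, C5, C6, C7, C8, C8a) whose only C=C is C6=C7, with a methyl on C6. Five stereocentres stand in one row around the fusion bond (C3, C3a, C4 on one side, C8a, C8 on the other), with configuration (3S,3aS,4R,8R,8aR). The angular methyl, H3a, the tertiary C3 hydroxyl and the C8 oxygen lie on one face (β); the isopropyl group and the C4 oxygen lie on the other (α). C8a is quaternary and sits next to the fully substituted carbinol C3, so the fusion hydrogen is flanked by two carbons without hydrogen. Fragile points are the tertiary alcohol (dehydration, and retro-aldol or β-elimination whenever C4 is a ketone), the allylic C8 ester (ionisation), and a free phenol beside two different esters of two secondary alcohols. The real difficulty is the cis-5,7 fusion with its quaternary centre, the correct sense of all five centres, and the differentiation of three oxygens. The key step exploits the fact that C3, C4 and C8, the oxygenated carbons around C3a–C8a, reproduce the oxygen pattern of a Wieland–Miescher-type decalin if C8a is bonded to C4 instead of C3a. One 1,2-shift of C8a from C4 to C3a then turns the six-membered rings A and B of that decalin into the five- and seven-membered rings.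

## Logic of the disconnections

23 to 22: the O–acyl bond of an aryl pivalate is cut. The phenol must stay masked through fluoride, oxidation, cuprate and acylation steps, and a silyl mask on the phenol could not be kept while alkyl silyl ethers are removed. The forward step must cleave one activated aryl ester beside two esters of hindered secondary alcohols.

22 to 20 and 21: the C8–O acyl bond is cut last, so that the allylic ester never meets reducing or organometallic reagents. The forward acylation must find the secondary allylic hydroxyl and leave the tertiary C3 hydroxyl alone.

20 to 19, 18, 17 and 15: the C8–H bond, the C6–CH3 bond and the C6=C7 unsaturation are removed in turn. Everything in ring B is traced to a C8 carbonyl that can enolise only toward C7, because C8a is quaternary. Ring B then carries a single oxygen, at the price of a late hydride delivery to the α face of C8 and two dehydrogenations that must spare the esters.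

15 to 14, then to 10 and 12 (12 from 11): the two Si–O bonds and the C4–O acyl bond are cut. The aroyl group doubles as the protecting group of the C4 oxygen, so no extra protection is spent there. Both alkyl silyl ethers are removed together, since no reagent would remove the hindered C8 silyl ether and keep a tertiary one. The acylation must reach a hindered secondary hydroxyl.

10 to 9: the C4–H bond is cut. The C4 carbinol comes from the ketone that the rearrangement leaves behind. Hydride must enter from the convex β face.

9 to 8: the bond C3a–C8a is cut and C8a is reconnected to C4. This is the strategic simplification: the cis-hydroazulenone becomes a trans-decalin 1,2-diol monosulfonate of the chiral pool. The forward step demands an equatorial leaving group on C3a antiperiplanar to C4–C8a, a free C4 hydroxyl as the only electron source, and a C3 oxygen that cannot push. The C3 oxygen is therefore carried as a triethylsilyl ether, because a trimethylsilyl ether there would not be trusted to survive osmylation, sulfonylation and alkoxide base.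

8 to 7 and 6: the S–O bond and both C–O bonds at C3a and C4 are cut, back to the C3a=C4 alkene. The forward dihydroxylation must take the α face, and sulfonylation must stop at the only secondary hydroxyl.

6 to 5, then to 3 and 4: the Si–O bond and the C3–isopropyl bond are cut. The forward 1,2-addition to the enone must come from the face opposite the angular methyl and must outrun enolisation.

3 to 2 and 1: the Si–O and C8–H bonds are cut, which ends at commercial 1. Its single stereocentre has the sense needed for C8a of 23. The C8 carbinol is a placeholder that is oxidised later. A ketal at C8 would save two steps but would put an axial oxygen on the α face of ring B, the face the dihydroxylation needs, so the equatorial silyl ether is kept.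

## Other disconnections considered

Alternative 1: The cut is at C8a–CH3 and C3a–C4. In the forward step Cu(OTf)2 with a chiral N-heterocyclic carbene (acting as monovalent copper) would transfer methyl from Me2Zn to the β-carbon C8a of cyclopentenone A2, and the zinc enolate at C3a would close the seven-membered ring on the tethered aldehyde to give A1. In its favour, one catalytic operation would make the quaternary centre, the ring and three stereocentres, and A1 already holds C6=C7, the C6 methyl and the C8 oxygen. After its key step it is clearly better in step economy than the chosen plan, which needs steps 11 to 15 for the same features, and it is equal in giving one enantiomer (catalyst control instead of chiral pool). Against it, β-substituted cyclopentenones are poor acceptors for quaternary-centre formation, and A2 holds a β,γ-unsaturated aldehyde that can slip into conjugation or take the organozinc directly. The seven-membered aldol closure is reversible, and A1 is a β-hydroxy ketone open to retro-aldol. Isopropyl would also still have to enter the C3 ketone of A1 from the concave α face, beside an enolisable C3a–H. The chosen plan sets C3 on a flat octalin where the angular methyl is the only bias, and forms the rings by migration in a preorganised frame with no entropic cost of cyclisation.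

Alternative 2: The cut removes the C7 methylene, so A3 would come from the trimethylsilyloxycyclopropane A4 of a cis-hydrindanone. In the forward step FeCl3 (trivalent iron) would oxidise A4 with cleavage of the internal C6–C8 bond to a β-chloro cycloheptanone, and NaOAc would eliminate HCl to the β-methyl enone A3. In its favour, it delivers in one operation the C8 carbonyl with C6=C7 and the C6 methyl, which the chosen route assembles in steps 12 to 14; on this point it is better. The direction of expansion is fixed because only C6 can carry the enol. It is equal to the chosen plan in still needing the late reduction at C8, with the same facial question. Against it, the stereochemical burden moves to a hydrindanone that already carries C3, C3a, C4 and C8a, for which no cheap enantiopure precursor is apparent. The tetrasubstituted silyl enol ether beside quaternary C8a is hard to form and to cyclopropanate. FeCl3 is Lewis acidic and oxidising toward a tertiary silyl ether. Overall the work before the key step is expected to be longer than the eight steps to 9.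

Alternative 3: The cut is at C3–C3a. In the forward step Rh2(OAc)4 (divalent rhodium) would decompose the α-diazo enone A6, and the carbenoid at C3a would insert into the tertiary C3–H bond to close the cyclopentane of A5. In its favour, the C3 configuration would be carried over with retention from an acyclic secondary silyl ether, which is more secure than the facial control that step 3 of the chosen plan needs; this is a point on which it is better. Insertion next to oxygen into a five-membered ring is the preferred mode, and the quaternary C8a excludes a β-hydride shift. Against it, A5 has its alkene at C5=C6 in conjugation with the C4 carbonyl, while the target needs C6=C7, so a deconjugation with ambiguous regiochemistry (C7 versus the methyl) would follow. Diazo transfer to the hindered carbon between a carbonyl and a quaternary centre is demanding. C3a would be formed next to a ketone and could epimerise. A6, a seven-membered ring with a quaternary stereocentre, would itself need an enantioselective synthesis. In mechanism both plans form the cyclopentane last; the chosen plan takes both ring sizes from a commercial decalin by one shift, which is expected to be shorter overall.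

Key step: step 7

Remark on the chemistry: the azulene locants of the target are used for every intermediate, the decalins included (C8a angular carbon, C4 the second fusion carbon of the decalin). β is the face of the angular methyl and α the opposite face. IBX is 2-iodoxybenzoic acid. Facial preferences in steps 3, 5, 8 and 15 are assumed as argued in the Why lines.

## Route

Step 1
Reactants: 1 (R)-Wieland–Miescher ketone
Product: 2 hydroxy enone (C8 hydroxyl β, cis to the angular methyl)
Conditions: NaBH4 (0.3 equiv), EtOH, −10 °C
Reagents that add atoms: none
Why: Chemoselective borohydride reduction of the saturated, non-conjugated carbonyl; hydride enters anti to the axial angular methyl and gives the equatorial hydroxyl cis to that methyl. The centre is a placeholder (oxidised in step 12), and its equatorial position keeps the α face of ring B free for step 5.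

Step 2
Reactants: 2 hydroxy enone
Product: 3 C8 tert-butyldimethylsilyl ether of 2
Conditions: TBSCl, imidazole, DMF, 40 °C
Reagents that add atoms: tert-butyldimethylsilyl chloride, CC(C)(C)[Si](C)(C)Cl
Why: Standard silylation of a secondary alcohol; the enone is untouched by imidazole.

Step 3
Reactants: 3 silyloxy enone; 4 isopropylmagnesium chloride
Product: 5 tertiary allylic alcohol (C3 hydroxyl β, isopropyl α)
Conditions: CeCl3, THF, −78 → 0 °C
Reagents that add atoms: isopropylmagnesium chloride (4), CC(C)[Mg]Cl
Why: Organocerium 1,2-addition to the enone carbonyl, which suppresses enolisation and β-hydride reduction by the branched reagent; the nucleophile approaches the flat enone anti to the axial angular methyl, which sets C3 with isopropyl α and hydroxyl β.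

Step 4
Reactants: 5 tertiary allylic alcohol
Product: 6 C3 triethylsilyl ether of 5
Conditions: TESOTf, 2,6-lutidine, CH2Cl2, −78 → 0 °C
Reagents that add atoms: triethylsilyl trifluoromethanesulfonate, CC[Si](CC)(CC)OS(=O)(=O)C(F)(F)F
Why: Silylation of a tertiary alcohol with a silyl triflate and a hindered base at low temperature, which avoids ionisation of the allylic carbinol; the triethylsilyl group is robust enough for steps 5 to 8, and a free C3 alkoxide would open a competing ring contraction in step 7.

Step 5
Reactants: 6 allylic silyl ether
Product: 7 trans-decalin cis-3a,4-diol (both hydroxyls α)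
Conditions: OsO4 (5 mol %), NMO, acetone/H2O, rt
Reagents that add atoms: osmium tetroxide, O=[Os](=O)(=O)=O; N-methylmorpholine N-oxide, C[N+]1([O-])CCOCC1
Why: Catalytic syn-dihydroxylation of the trisubstituted alkene; attack is expected on the α face, anti to the allylic silyloxy group on C3 and to the axial angular methyl on C8a. This gives the trans-decalin with C4–OH axial α and C3a–OH equatorial α.

Step 6
Reactants: 7 cis-3a,4-diol
Product: 8 3a-methanesulfonate of 7 (C4 hydroxyl free)
Conditions: MsCl, Et3N, CH2Cl2, −10 °C
Reagents that add atoms: methanesulfonyl chloride, CS(=O)(=O)Cl
Why: Sulfonylation by way of sulfene reaches the hindered secondary hydroxyl; the tertiary C4 hydroxyl does not react under these conditions.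

Step 7
Reactants: 8 trans-decalin 3a,4-diol 3a-mesylate
Product: 9 cis-fused hydroazulen-4-one
Conditions: KOtBu (1.1 equiv), THF/t-BuOH, −20 → 0 °C; pH 7 buffer
Reagents that add atoms: none
Why: KOtBu deprotonates the tertiary C4 hydroxyl, and the alkoxide drives a concerted 1,2-shift, the pinacol-type (semipinacol) rearrangement by which decalin 1,2-diol monosulfonates are known to give hydroazulenones: the C4–C8a bond, antiperiplanar to the equatorial C3a–O bond of the mesylate in the chair of ring A, moves to C3a as mesylate leaves and C4 becomes the carbonyl. Neither ring is closed by cyclisation; the one shift contracts ring A to the cyclopentane (C8a, C1, C2, C3, C3a) and expands ring B to the cycloheptanone (C3a, C4 to C8, C8a), so no ring-size selectivity or entropic cost arises. The one new stereocentre, C3a, is set by inversion (C8a enters opposite the leaving group), with retention at the migrating C8a; because the mesylate is trans to the C3 oxygen, H3a ends cis to that oxygen and to the angular methyl, which is the cis fusion. The step needs migration of C8a and not of C5 or C2: C4–C5 is gauche to the leaving group, and C3–C2, though antiperiplanar, has no electron push because the C3 oxygen is a triethylsilyl ether that is anti to C4 and so cannot migrate to the alkoxide. Epoxide formation is excluded because the C4 oxygen is cis to the mesylate, and elimination because C3 and C4 carry no hydrogen. Release of the syn-axial isopropyl/hydroxyl strain of 8 adds driving force. A small excess of base, low temperature and a buffered quench limit enolisation of 9 toward C3a, which would epimerise the fusion or expel the β-silyloxy group.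

Step 8
Reactants: 9 hydroazulen-4-one
Product: 10 C4 alcohol (hydroxyl α, trans to H3a)
Conditions: NaBH4, MeOH/THF, −20 °C
Reagents that add atoms: none
Why: Borohydride reduction; hydride is expected to attack from the convex β face of the cis-fused bicycle, since the α face is covered by the cyclopentane ring and its α-isopropyl group, which places the hydroxyl α. Prompt reduction also removes the β-silyloxy ketone, the most base-sensitive array of the route.

Step 9
Reactants: 11 4-hydroxybenzoic acid
Product: 12 4-(pivaloyloxy)benzoic acid
Conditions: PivCl, NaOH, H2O/THF, 0 °C; then HCl
Reagents that add atoms: pivaloyl chloride, CC(C)(C)C(Cl)=O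
Why: Schotten–Baumann acylation of the phenoxide. A pivalate is chosen because it should withstand DMAP, fluoride, cuprate and borohydride, yet remains an activated aryl ester for the last step.

Step 10
Reactants: 10 C4 alcohol; 12 4-(pivaloyloxy)benzoic acid
Product: 14 C4 4-(pivaloyloxy)benzoate, via 4-(pivaloyloxy)benzoyl chloride 13 (not isolated)
Conditions: 12, (COCl)2, cat. DMF, CH2Cl2, rt; concentrate; then 10, Et3N, DMAP, CH2Cl2, rt → 40 °C
Reagents that add atoms: 4-(pivaloyloxy)benzoic acid (12), CC(C)(C)C(=O)Oc1ccc(cc1)C(=O)O
Why: Acid chloride formation followed by DMAP-catalysed acylation, the forcing variant suited to a hindered secondary alcohol; 10 has no other free hydroxyl, and the aroyl group serves at once as protection of the C4 oxygen.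

Step 11
Reactants: 14 bis-silyl ether
Product: 15 C3,C8-diol
Conditions: HF·pyridine, pyridine/THF, 0 °C → rt
Reagents that add atoms: none
Why: Acidic fluoride desilylation removes the tertiary triethylsilyl and the hindered secondary tert-butyldimethylsilyl ether and leaves both aryl and alkyl esters; the free tertiary hydroxyl is no longer a liability because C4 is not a ketone.

Step 12
Reactants: 15 C3,C8-diol
Product: 17 cyclohept-6-en-8-one, via C8 ketone 16 (not isolated)
Conditions: IBX (4 equiv), DMSO, rt → 75 °C
Reagents that add atoms: none
Why: IBX oxidises the secondary alcohol to the ketone and, on warming, dehydrogenates it (IBX dehydrogenation of ketones by way of the enol). C8a is quaternary, so only C7 can enolise and the double bond can form only at C6=C7; the tertiary alcohol and the esters are inert.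

Step 13
Reactants: 17 enone
Product: 18 6-methyl ketone (C6 epimers, both used)
Conditions: MeLi, CuI, Et2O, −78 → −40 °C
Reagents that add atoms: lithium dimethylcuprate (from MeLi and CuI), [Li+].C[Cu-]C
Why: Conjugate addition of a Gilman cuprate to the unhindered β-carbon C6; cuprates do not attack the esters at this temperature, and one further equivalent is consumed by the tertiary hydroxyl. The C6 configuration is irrelevant because step 14 removes it.

Step 14
Reactants: 18 6-methyl ketone
Product: 19 6-methylcyclohept-6-en-8-one
Conditions: IBX (2 equiv), DMSO/fluorobenzene, 70 °C
Reagents that add atoms: none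
Why: Second IBX dehydrogenation, again possible only across C6–C7, gives the β-methyl enone. Reagent and time are limited because the C4 ester is a vinylogous β-leaving group and further γ-oxidation is conceivable.

Step 15
Reactants: 19 β-methyl enone
Product: 20 allylic alcohol (C8 hydroxyl β, cis to the angular methyl)
Conditions: NaBH4, CeCl3·7H2O, MeOH, −78 °C
Reagents that add atoms: none
Why: Luche reduction, which is 1,2-selective. Hydride is expected to enter anti to the angular methyl on the neighbouring C8a (α face), as in step 1 and in other ketones flanked by a methyl-bearing quaternary fusion carbon, which gives the β-hydroxyl.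

Step 16
Reactants: 20 allylic alcohol; 21 3-methylbutanoic acid
Product: 22 C8 3-methylbutanoate
Conditions: DCC, DMAP, CH2Cl2, rt
Reagents that add atoms: 3-methylbutanoic acid (21), CC(C)CC(=O)O
Why: Steglich esterification under neutral conditions suits the ionisable allylic alcohol; the tertiary C3 hydroxyl is too hindered to compete.

Step 17
Reactants: 22 pivalate-protected diester
Product: 23 target, (3S,3aS,4R,8R,8aR)-3-hydroxy-6,8a-dimethyl-8-[(3-methylbutanoyl)oxy]-3-(propan-2-yl)-1,2,3,3a,4,5,8,8a-octahydroazulen-4-yl 4-hydroxybenzoate
Conditions: pyrrolidine, THF, rt
Reagents that add atoms: none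
Why: Aminolysis of an aryl ester: the phenolic pivalate is an activated ester, whereas the two esters of hindered secondary alcohols should not react with a secondary amine at room temperature.

## Compound list

1 | (R)-Wieland–Miescher ketone, (8aR)-8a-methyl-3,4,8,8a-tetrahydronaphthalene-1,6(2H,7H)-dione | C[C@@]12CCC(=O)C=C1CCCC2=O | starting material
2 | (4aR,5R)-5-hydroxy-4a-methyl-4,4a,5,6,7,8-hexahydronaphthalen-2(3H)-one (hydroxyl cis to angular methyl) | O[C@@H]1CCCC2=CC(=O)CC[C@@]12C | intermediate
3 | (4aR,5R)-5-[(tert-butyldimethylsilyl)oxy]-4a-methyl-4,4a,5,6,7,8-hexahydronaphthalen-2(3H)-one | CC(C)(C)[Si](C)(C)O[C@@H]1CCCC2=CC(=O)CC[C@@]12C | intermediate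
4 | isopropylmagnesium chloride | CC(C)[Mg]Cl | starting material
5 | (2S,4aR,5R)-5-[(tert-butyldimethylsilyl)oxy]-4a-methyl-2-(propan-2-yl)-2,3,4,4a,5,6,7,8-octahydronaphthalen-2-ol (hydroxyl β, isopropyl α) | CC(C)(C)[Si](C)(C)O[C@@H]1CCCC2=C[C@@](O)(C(C)C)CC[C@@]12C | intermediate
6 | triethylsilyl ether of 5 (C3–OTES β, C8–OTBS β, C3a=C4 alkene) | CC(C)(C)[Si](C)(C)O[C@@H]1CCCC2=C[C@@](O[Si](CC)(CC)CC)(C(C)C)CC[C@@]12C | intermediate
7 | trans-decalin 3a,4-diol (C3a–OH and C4–OH α; C3–OTES β, isopropyl α; C8–OTBS β; 8a-methyl β) | CC(C)(C)[Si](C)(C)O[C@@H]1CCC[C@]2(O)[C@@H](O)[C@@](O[Si](CC)(CC)CC)(C(C)C)CC[C@@]12C | intermediate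
8 | trans-decalin 3a,4-diol 3a-methanesulfonate (equatorial α-mesylate, free axial α C4–OH) | CC(C)(C)[Si](C)(C)O[C@@H]1CCC[C@]2(O)[C@@H](OS(C)(=O)=O)[C@@](O[Si](CC)(CC)CC)(C(C)C)CC[C@@]12C | intermediate
9 | cis-fused hydroazulen-4-one (8a-methyl β, H3a β, C3–OTES β, isopropyl α, C8–OTBS β) | O=C1CCC[C@@H](O[Si](C)(C)C(C)(C)C)[C@]2(C)CC[C@](O[Si](CC)(CC)CC)(C(C)C)[C@H]12 | intermediate
10 | hydroazulen-4α-ol derived from 9 (C4–OH α, trans to H3a) | O[C@@H]1CCC[C@@H](O[Si](C)(C)C(C)(C)C)[C@]2(C)CC[C@](O[Si](CC)(CC)CC)(C(C)C)[C@H]12 | intermediate
11 | 4-hydroxybenzoic acid | OC(=O)c1ccc(O)cc1 | starting material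
12 | 4-[(2,2-dimethylpropanoyl)oxy]benzoic acid | CC(C)(C)C(=O)Oc1ccc(cc1)C(=O)O | intermediate
13 | 4-[(2,2-dimethylpropanoyl)oxy]benzoyl chloride (not isolated) | CC(C)(C)C(=O)Oc1ccc(cc1)C(Cl)=O | intermediate
14 | C4α 4-(pivaloyloxy)benzoate of 10 | CC(C)(C)C(=O)Oc1ccc(cc1)C(=O)O[C@@H]1CCC[C@@H](O[Si](C)(C)C(C)(C)C)[C@]2(C)CC[C@](O[Si](CC)(CC)CC)(C(C)C)[C@H]12 | intermediate
15 | C3β,C8β-diol C4α-aroyl ester | CC(C)(C)C(=O)Oc1ccc(cc1)C(=O)O[C@@H]1CCC[C@@H](O)[C@]2(C)CC[C@](O)(C(C)C)[C@H]12 | intermediate
16 | C8 ketone of 15 (not isolated) | CC(C)(C)C(=O)Oc1ccc(cc1)C(=O)O[C@@H]1CCCC(=O)[C@]2(C)CC[C@](O)(C(C)C)[C@H]12 | intermediate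
17 | C6=C7 enone with C8 carbonyl | CC(C)(C)C(=O)Oc1ccc(cc1)C(=O)O[C@@H]1CC=CC(=O)[C@]2(C)CC[C@](O)(C(C)C)[C@H]12 | intermediate
18 | 6-methyl C8 ketone (C6 configuration undefined) | CC(C)(C)C(=O)Oc1ccc(cc1)C(=O)O[C@@H]1CC(C)CC(=O)[C@]2(C)CC[C@](O)(C(C)C)[C@H]12 | intermediate
19 | 6-methyl C6=C7 enone with C8 carbonyl | CC(C)(C)C(=O)Oc1ccc(cc1)C(=O)O[C@@H]1CC(C)=CC(=O)[C@]2(C)CC[C@](O)(C(C)C)[C@H]12 | intermediate
20 | C8β allylic alcohol (hydroxyl cis to angular methyl) | CC(C)(C)C(=O)Oc1ccc(cc1)C(=O)O[C@@H]1CC(C)=C[C@@H](O)[C@]2(C)CC[C@](O)(C(C)C)[C@H]12 | intermediate
21 | 3-methylbutanoic acid | CC(C)CC(=O)O | starting material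
22 | C8β 3-methylbutanoate, C4α 4-(pivaloyloxy)benzoate | CC(C)(C)C(=O)Oc1ccc(cc1)C(=O)O[C@@H]1CC(C)=C[C@@H](OC(=O)CC(C)C)[C@]2(C)CC[C@](O)(C(C)C)[C@H]12 | intermediate
23 | (3S,3aS,4R,8R,8aR)-3-hydroxy-6,8a-dimethyl-8-[(3-methylbutanoyl)oxy]-3-(propan-2-yl)-1,2,3,3a,4,5,8,8a-octahydroazulen-4-yl 4-hydroxybenzoate | CC1=C[C@@H](OC(=O)CC(C)C)[C@]2(C)CC[C@](O)(C(C)C)[C@@H]2[C@H](OC(=O)c3ccc(O)cc3)C1 | target

## Step count and least certain steps

Total step count: 17. Longest linear sequence: 16 steps (1 to 23 through steps 1 to 8 and 10 to 17); step 9 is a one-step branch.

Step 7 (key step). The most likely failure is loss of the C3 silyl group under the alkoxide, followed by the competing shift of C2, or decay of 9 once formed: enolisation toward C3a with epimerisation of the fusion or expulsion of the β-silyloxy group. The fallback changes the activation from a free alkoxide in base to a Lewis-acid-assisted shift with immediate trapping. It sets out from 8: Et3Al in CH2Cl2 at −78 °C converts the C4 hydroxyl into its aluminium alkoxide and assists departure of the mesylate, so the same antiperiplanar shift takes place under non-basic conditions. DIBAL-H added to the same flask reduces the ketone as it forms (organoaluminium-promoted pinacol-type rearrangement with in-flask reduction). The sequence comes back at 10, and 9 is never exposed to base. No new compound arises.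

Step 5. The most likely failure is poor facial selectivity. The α face that the reagent must use also carries the isopropyl group of C3, so the anti-to-oxygen and anti-to-methyl preferences are opposed by a steric one, and attack on the β face would lead after step 7 to the wrong C3a epimer. The fallback uses a cis-hydroxylation whose facial outcome is the reverse of that of OsO4, the Woodward cis-hydroxylation. It sets out from 6: I2 and AgOAc in acetic acid form the iodonium ion on the more accessible face and acetate opens it at the tertiary C4 from the opposite face, which gives the trans-iodo acetate F1. Warming in wet acetic acid lets the acetate displace iodide with inversion at C3a through the cyclic acetoxonium ion, whose hydrolysis gives the cis-hydroxy acetate F2 on the face that OsO4 avoids. K2CO3 in methanol removes the acetate, and the route comes back at 7.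

Step 15. The most likely failure is hydride delivery from the convex β face, syn to the angular methyl, because the cyclopentane ring shields the α face; this would give the C8 epimer. The fallback accepts that outcome and corrects it by inversion instead of by another reduction. It sets out from 19: the Luche reduction then gives the epimeric alcohol F3, which is esterified with 21 under Mitsunobu conditions (PPh3, DIAD, THF). Inversion at C8 installs the 3-methylbutanoate with the required β configuration, and the route comes back at 22. Attack at the methyl-bearing C6 terminus is disfavoured.

Step 3. The most likely failure is enolisation of 3 to its dienolate or β-hydride transfer from the branched reagent in place of addition, together with incomplete facial selectivity. The fallback replaces the sp3 nucleophile by a planar sp2 one and adds a selective hydrogenation. It sets out from 3: isopropenylmagnesium bromide with CeCl3 adds in 1,2-fashion to give the isopropenyl carbinol F4. Hydrogenation with RhCl(PPh3)3 and H2 in benzene saturates only the 1,1-disubstituted alkene, since the ring alkene is trisubstituted and flanked by two fully substituted carbons, and the route comes back at 5.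

## Further compounds

F0 | step 7 | none | none
F1 | step 5 | trans-iodo acetate (C3a–I β, C4–OAc α) of 6 | CC(C)(C)[Si](C)(C)O[C@@H]1CCC[C@]2(OC(C)=O)[C@H](I)[C@@](O[Si](CC)(CC)CC)(C(C)C)CC[C@@]12C
F2 | step 5 | cis-hydroxy acetate (C3a–OH α, C4–OAc α; the regioisomeric monoacetate converges) | CC(C)(C)[Si](C)(C)O[C@@H]1CCC[C@]2(OC(C)=O)[C@@H](O)[C@@](O[Si](CC)(CC)CC)(C(C)C)CC[C@@]12C
F3 | step 15 | C8α allylic alcohol, C8 epimer of 20 | CC(C)(C)C(=O)Oc1ccc(cc1)C(=O)O[C@@H]1CC(C)=C[C@H](O)[C@]2(C)CC[C@](O)(C(C)C)[C@H]12
F4 | step 3 | isopropenyl analogue of 5 (tertiary hydroxyl β, isopropenyl α) | CC(C)(C)[Si](C)(C)O[C@@H]1CCCC2=C[C@@](O)(C(C)=C)CC[C@@]12C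
A1 | alternative 1 | cis-fused hydroazulen-3-one with C4 hydroxyl and C8 4-methoxybenzyl ether | CC1=C[C@@H](OCc3ccc(OC)cc3)[C@]2(C)CCC(=O)[C@@H]2[C@H](O)C1
A2 | alternative 1 | 3-substituted cyclopent-2-enone with a (Z)-configured tether ending in an aldehyde | O=C1C=C(CC1)[C@H](OCc1ccc(OC)cc1)/C=C(C)\CC=O
A3 | alternative 2 | hydroazulen-8-one with C6=C7 enone, C3 triethylsilyl and C4 tert-butyldimethylsilyl ethers | CC1=CC(=O)[C@]2(C)CC[C@](O[Si](CC)(CC)CC)(C(C)C)[C@@H]2[C@H](O[Si](C)(C)C(C)(C)C)C1
A4 | alternative 2 | trimethylsilyloxycyclopropane of the cis-hydrindanone (cyclopropane face undefined) | CC12CC1(O[Si](C)(C)C)[C@]3(C)CC[C@](O[Si](CC)(CC)CC)(C(C)C)[C@@H]3[C@H](O[Si](C)(C)C(C)(C)C)C2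
A5 | alternative 3 | bicyclic C4 enone (C5=C6) with C3 and C8 tert-butyldimethylsilyl ethers | CC1=CC(=O)[C@@H]2[C@@](C)(CC[C@]2(O[Si](C)(C)C(C)(C)C)C(C)C)[C@H](O[Si](C)(C)C(C)(C)C)C1
A6 | alternative 3 | α-diazo cycloheptenone with the silyloxy-isopentyl side chain on C8a | CC1=CC(=O)C(=[N+]=[N-])[C@@](C)(CC[C@H](O[Si](C)(C)C(C)(C)C)C(C)C)[C@H](O[Si](C)(C)C(C)(C)C)C1
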